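Slowness is what I see first: the ash run, with 5.7 equiv of third substrate, still holds 77.1% of its starting material at 40.0 min, more than the 19.4% of the maple run with 0.88 equiv. The target suffers as well, and my next decision hangs on that: the flasks of the new row differ in third substrate and stop at 40 min, so which of them do I charge if I want target in hand and a reading that stands clear of the scatter?

| flask | starting material | reagent | second substrate | third substrate | remark | time |
|---|---|---|---|---|---|---|
| maple | 20 mM | 1.5 equiv | 2 equiv | 0.88 equiv | run made earlier |  |
| larch | 20 mM | 1.5 equiv | 2 equiv | 2.3 equiv | run made earlier |  |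
| ash | 20 mM | 1.5 equiv | 2 equiv | 5.7 equiv | run made earlier |  |
| Wednesday's | 20 mM | 1.50 equiv | 2.00 equiv | 1.00 equiv |  | 40 min |
| Monday's | 20 mM | 1.50 equiv | 2.00 equiv | 1.50 equiv |  | 40 min |
| Sunday's | 20 mM | 1.50 equiv | 2.00 equiv | 2.50 equiv |  | 40 min |
| Thursday's | 20 mM | 1.50 equiv | 2.00 equiv | 3.00 equiv |  | 40 min |
| Tuesday's | 20 mM | 1.50 equiv | 2.00 equiv | 5.00 equiv |  | 40 min |

| run | time / min | target / % | starting material / % |
|---|---|---|---|
| maple | 3.00 | 15.7 | 78.9 |
| maple | 8.00 | 23.4 | 57.3 |
| maple | 15.0 | 22.5 | 39.7 |
| maple | 40.0 | 11.4 | 19.4 |
| larch | 5.00 | 15.6 | 75.0 |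
| larch | 15.0 | 11.7 | 58.6 |
| larch | 25.0 | 6.8 | 53.5 |
| larch | 40.0 | 2.6 | 50.1 |
| ash | 3.00 | 9.6 | 87.6 |
| ash | 8.00 | 6.5 | 82.2 |
| ash | 15.0 | 3.3 | 79.4 |
| ash | 40.0 | 0 | 77.1 |

(scatter of a reading: 0.3 percentage points)

- the earlier runs were read with a standard deviation of 0.3 percentage points
- "hardly changes" means that all values lie within two and a half points (for a concentration: within two and a half percent of the largest)

- amount of target at the end, in percent of the starting material charged for Wednesday's, Monday's, Sunday's, Thursday's, Tuesday's, in this order
- how the row runs (rises all the way / falls, then rises / hardly changes / rises, then falls / falls all the way)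

The end values are remainders: the maple target goes from 23.4% down to 11.4%, the larch target from 15.6% down to 2.6%. I compare remainders by ratio, so I work on a logarithmic scale. Between the maple and larch ends, ln(target) drops by 1.04 for each equivalent of third substrate. This g, the drop of ln(end target) per equivalent of third substrate, has its zero at a flat row. The ash end reads 0%, which has no logarithm, so two runs carry g, and it remains a reading, since the larch end of 2.6% bears a scatter of 0.3 percentage points.

Walking from the maple end at this g, I reckon 10.1% for Wednesday's flask and 5.98% for Monday's. Walking from the larch end, I reckon 2.11% for Sunday's, 1.25% for Thursday's and 0.156% for Tuesday's. So I charge Wednesday's flask, whose reckoned target is higher than that of any other, and I leave Tuesday's, whose reckoned target is smaller than the scatter of one reading.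

The forecast gives 9.5%, 6%, 2.2%, 1.3% and 0.1%, a row that falls all the way, on the ground “The log of target falls about one unit per equiv”, and its first point stands below mine.

The flasks give 10.2%, 5.67%, 1.87%, 1.24% and 0.438%, so the row falls all the way.

    starting material + reagent → target (k = 2.88 /M/min)
    second substrate + reagent → second product (k = 0.0406 /M/min)
    third substrate + reagent → third product (k = 5.37 /M/min)
    second substrate → decomposition product (k = 9.76 × 10⁻⁵ /min)
    starting material + target → side product (k = 4.37 /M/min)
    target → over-reaction product (k = 0.0268 /min)

In Wednesday's flask the target is made 2.02 times faster than it is used up at 4.43 min, each step taken net, but at 40.0 min that ratio stands at 0.338. From Wednesday's flask to Monday's, g comes out at 1.17. From Thursday's flask to Tuesday's it comes out at 0.520, half the maple-to-larch reading.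

The data are calculated for an exercise, noise included.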